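The runs are calculated from invented constants; noise was put on by code.

The X in a closed flask is conserved: counted by its X, what stands in X, D, L and J stays at the charge, so once X and D are gone L and J make up the charge between them, and we call the fraction of the charge in L y. You asked for a quick number on this flask, so here is ours.

common to all: X 10 mM
- gamma: E 2 equiv; run made earlier
- alpha: E 8 equiv; run made earlier
- flask: E 4.00 equiv; time 3.0 h

| run | time / min | X / % | L / % |
|---|---|---|---|
| gamma | 25.0 | 3.0 | 36.5 |
| gamma | 50.0 | 0.4 | 36.1 |
| gamma | 80.0 | 0 | 37.9 |
| gamma | 120 | 0 | 37.4 |
| alpha | 25.0 | 0 | 55.1 |
| alpha | 50.0 | 0 | 57.8 |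
| alpha | 80.0 | 0 | 56.1 |
| alpha | 120 | 0 | 56.2 |

(readings scatter by 1 percentage point)

- a species is counted by the X in it: one J counts as two
- the numbers in the tables scatter by 1 percentage point (one standard deviation)
- reactions considered so far: X + E -> L; X <-> D; X + L -> J
- the reaction counts as stopped when no species that holds the X changes by six tenths of a point or more over the second half of the time

- which holds at 3.0 h: what has brought the reaction to rest, or that it has not come to rest (forward and back rates have come level / all of X has reacted / E has run out first / it is still moving)
- share of the X used up at 3.0 h
- L at 3.0 h, in percent of the X charged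
- amount of L if the flask were left three thousand times as long, in percent of the X charged

X looks like the limiting reagent in gamma, charged with 2 equiv of E: that run reads 0% X at 80.0 min, and its L stays flat within the scatter to 120 min, so we expect the flask to be at rest by 3.0 h, later than that last reading. The yield is a race from which X cancels, since each X that leaves the pool of X and D goes either to L or, taking one L along, to J. Let ρ be the rate of X + E over the rate of X + L with L at the full charge; y then gains (ρ − y)/(ρ + y) per X spent. For large ρ, y ends near 1 − 1/ρ; for small ρ, it stops at ρ. The join y = ρ/(1 + ρ) meets both ends, so the end odds, y/(1 − y), read ρ. The last readings give 0.597 for gamma and 1.28 for alpha, so, as read through their scatter, the odds rise as E to the power 0.551. At 4.00 equiv we commit to 0.876, the end odds of L, which makes y 46.7%.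

Your hunch, the forecast, says all of X has reacted, conversion 100%, y 47% and 49% in the long run, holding that “L depends only weakly on E, so the loss competes with the E step”. We part on the long run, where the flat L of gamma and alpha suggests to us no gain.

The flask gives: all of X has reacted, conversion >99.9%, y 48.1%, and 48.1% in the long run.

    X + E → L, rate k1*[X]*[E]^0.5 (k = 1.40 M⁻⁰·⁵ min⁻¹)
    X ⇌ D (K = 1.80, k = 0.210 min⁻¹)
    X + L → J (k = 33.0 M⁻¹ min⁻¹)

The flask's odds come to 0.927 against our 0.876, and its y has moved by 5 points at the nearest 2.79 equiv of E below and 5.85 equiv above. Take the neighbouring flask with 2.5 mM of X at the same equivalents. The race scales the odds by the charge ratio to the power 1 minus 0.551, which lifts them to 1.63 and y to 62.0%. That neighbouring flask holds 36.1% J and 63.8% L at 3.0 h.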